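The route rests on cutting C4a–C5 and C8a–C8, so the dihydroxybenzene ring of the naphthazarin (C4a, C5, C6, C7, C8, C8a) is made last. The feature exploited is that this ring carries para oxygens at C5 and C8, and that the naphthazarin is simply the bis-enol of a 4a,8a-dihydro-1,4,5,8-tetraone. A furan silyloxylated at both α-carbons therefore supplies C5–C8 with both oxygens at the final oxidation level. Cycloaddition, loss of the oxygen bridge and enolisation complete the chromophore in one operation, without oxidant. The dienophile is an (R)-configured monosubstituted benzoquinone that already carries the prenyl chain and the silyl-protected hydroxyisovalerate at C1'.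

Key step: step 7

Remark on numbering: target numbering is used (side chain on C2, carbonyls C1/C4, hydroxyls C5/C8, carbinol carbon C1'). Naphthazarin tautomers interconvert rapidly and are drawn as in the target.
Remark on configuration: at C1' the order O > ring carbon > CH2 > H holds in 2–4, 8, 9 and 12–15, so the descriptor stays (R) throughout.
Remark on the diene: 2,5-bis(trimethylsilyloxy)furan is moisture-sensitive and seldom stocked, so it is made fresh from succinic anhydride.
Remark on precursor design: a free tertiary OH would protonate the diene. Triethylsilyl is chosen because it should outlast brief Ce(IV) exposure (unlike trimethylsilyl) and still leave under buffered HF (unlike a tertiary tert-butyldimethylsilyl ether).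

Step 1
Reactants: 1 2,5-dimethoxybenzaldehyde
Product: 3 (R)-1-(2,5-dimethoxyphenyl)but-3-en-1-ol, via borinate ester 2 (not isolated)
Conditions: (+)-Ipc2B(allyl) [commercial solution, (−)-α-pinene series] (1.2 equiv), Et2O, −78 °C; then 3 M NaOH, 30% H2O2, 0 °C → rt
Reagents that add atoms: (+)-B-allyldiisopinocampheylborane, C=CCB([C@H]1C[C@H]2C[C@@H]([C@@H]1C)C2(C)C)[C@H]1C[C@H]2C[C@@H]([C@@H]1C)C2(C)C
Why: Brown asymmetric allylboration runs through a closed chair-like Zimmerman–Traxler transition state in which the isopinocampheyl groups of the (−)-α-pinene series steer the allyl group to the Re face of the aldehyde, setting C1' as (R) (the enantiomeric reagent is the one that gives (S)-carbinols from benzaldehydes).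

Step 2
Reactants: 3 (R)-1-(2,5-dimethoxyphenyl)but-3-en-1-ol
Product: 4 (R)-1-(2,5-dimethoxyphenyl)-4-methylpent-3-en-1-ol
Conditions: Grubbs II (3 mol%), 2-methylbut-2-ene (large excess)/CH2Cl2, 40 °C, sealed tube
Reagents that add atoms: 2-methylbut-2-ene, CC=C(C)C
Why: Olefin cross-metathesis of a terminal alkene with a large excess of 2-methylbut-2-ene transfers the isopropylidene unit, is driven by escape of a volatile alkene, and does not touch the carbinol stereocentre.

Step 3
Reactants: 5 3-hydroxy-3-methylbutanoic acid
Product: 7 3-methyl-3-(triethylsilyloxy)butanoic acid, via bis-silylated ester 6 (not isolated)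
Conditions: TESOTf (2.3 equiv), 2,6-lutidine (3 equiv), CH2Cl2, 0 °C; then K2CO3 (1 equiv), THF/MeOH/H2O, 0 °C; aq. KHSO4 to pH 4
Reagents that add atoms: triethylsilyl triflate, CC[Si](CC)(CC)OS(=O)(=O)C(F)(F)F
Why: Silyl triflate/hindered-base silylation covers even a tertiary alcohol, and because a silyl ester is far more labile than a tertiary silyl ether, the mild carbonate hydrolysis should free only the acid.

Step 4
Reactants: 4 (R)-1-(2,5-dimethoxyphenyl)-4-methylpent-3-en-1-ol; 7 3-methyl-3-(triethylsilyloxy)butanoic acid
Product: 8 (R)-1-(2,5-dimethoxyphenyl)-4-methylpent-3-en-1-yl 3-methyl-3-(triethylsilyloxy)butanoate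
Conditions: DCC (1.3 equiv), DMAP (0.2 equiv), CH2Cl2, 0 °C → rt
Reagents that add atoms: none
Why: Steglich esterification transfers the activated acyl group to the carbinol oxygen, so the C1'–O bond is never broken and (R) is retained, while the silyl ether prevents self-acylation of the acid.

Step 5
Reactants: 8 (R)-1-(2,5-dimethoxyphenyl)-4-methylpent-3-en-1-yl 3-methyl-3-(triethylsilyloxy)butanoate
Product: 9 (R)-1-(3,6-dioxocyclohexa-1,4-dien-1-yl)-4-methylpent-3-en-1-yl 3-methyl-3-(triethylsilyloxy)butanoate
Conditions: CAN (2.5 equiv), MeCN/H2O (3:1), −5 to 0 °C, 15 min; cold water/brine, EtOAc; short SiO2 plug, dried azeotropically, kept dark, used at once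
Reagents that add atoms: water, O
Why: In ceric ammonium nitrate oxidative demethylation of a hydroquinone dimethyl ether the dimethoxyarene is by far the most easily oxidised π system, so the quinone should form within minutes at 0 °C, a window in which trisubstituted alkenes, esters and hindered triethylsilyl ethers are known to persist.

Step 6
Reactants: 10 succinic anhydride
Product: 11 2,5-bis(trimethylsilyloxy)furan
Conditions: TMSOTf (2.2 equiv), Et3N (2.5 equiv), Et2O, 0 °C → rt; pentane extraction, bulb-to-bulb distillation under Ar
Reagents that add atoms: trimethylsilyl triflate, C[Si](C)(C)OS(=O)(=O)C(F)(F)F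
Why: Double soft enolisation and O-silylation of the cyclic anhydride (silyl triflate/tertiary amine) gives a bis-silyl ketene acetal that is stabilised as an aromatic furan and can be distilled away from the ammonium salt.

Step 7
Reactants: 9 (R)-1-(3,6-dioxocyclohexa-1,4-dien-1-yl)-4-methylpent-3-en-1-yl 3-methyl-3-(triethylsilyloxy)butanoate; 11 2,5-bis(trimethylsilyloxy)furan
Product: 14 O-triethylsilyl-β-HIVS, via oxa-bridged cycloadduct 12 (not isolated), via 4a,8a-dihydrotetraone 13 (not isolated)
Conditions: 11 (1.3 equiv), CH2Cl2, −40 °C → rt, Ar, dark; then THF/aq. citrate buffer (pH 4–5), 0 °C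
Reagents that add atoms: none
Why: The high-lying HOMO of the doubly oxygenated furan 11 and the low-lying LUMO of the enedione in 9 engage in a normal-electron-demand Diels–Alder reaction that forms C4a–C5 and C8a–C8 in one suprafacial event and gives the 7-oxanorbornene 12, whose two bridgeheads are mixed silyl ketals. Weakly acidic water removes both trimethylsilyl groups, the bridge oxygen leaves with them, and tetraone 13 enolises at C4a–H and C8a–H to the doubly hydrogen-bonded aromatic naphthazarin, a thermodynamic sink reached without oxidant or reductant. The closest known reaction type is the cycloaddition of 2,5-bis(silyloxy)furans to p-benzoquinone and 1,4-naphthoquinone, which furnishes naphthazarin and quinizarin by the same cascade. The only ring closed, C4a–C5–C6–C7–C8–C8a, arises by intermolecular [4+2] annulation in which the four furan carbons span the two dienophile carbons, so no chain-cyclisation mode has to be won. No lasting stereocentre is formed, since C4a, C5, C8 and C8a all end up sp2 and endo/exo or facial preferences are irrelevant, while C1' is a spectator that meets only neutral to weakly acidic media. What is needed is site selectivity between the two quinone C=C bonds, and the branched C1' substituent secures it by making C2=C3 trisubstituted and shielded; the twofold symmetry of 11 leaves no regiochemical choice, the electron-rich prenyl alkene is mismatched with an electron-rich diene, and the silyl ether removes the one proton source that would quench 11.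

Step 8
Reactants: 14 O-triethylsilyl-β-HIVS
Product: 15 β-HIVS, (R)-1-(5,8-dihydroxy-1,4-dioxo-1,4-dihydronaphthalen-2-yl)-4-methylpent-3-en-1-yl 3-hydroxy-3-methylbutanoate
Conditions: HF·pyridine, pyridine, THF, 0 °C → rt (polypropylene vessel); pH 6–7 phosphate buffer work-up
Reagents that add atoms: none
Why: Fluoride-mediated desilylation under acidic buffering, driven by the strong Si–F bond, cleaves the triethylsilyl ether without generating alkoxide or phenoxide, so the base-sensitive naphthazarin, the C1' ester, the alkene and the stereocentre should remain untouched.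

Compound list
1 | 2,5-dimethoxybenzaldehyde | COc1ccc(OC)c(C=O)c1 | starting material
2 | (R)-1-(2,5-dimethoxyphenyl)but-3-en-1-yl diisopinocampheylborinate | C=CC[C@@H](OB([C@H]1C[C@H]2C[C@@H]([C@@H]1C)C2(C)C)[C@H]1C[C@H]2C[C@@H]([C@@H]1C)C2(C)C)c1cc(OC)ccc1OC | intermediate
3 | (R)-1-(2,5-dimethoxyphenyl)but-3-en-1-ol | C=CC[C@@H](O)c1cc(OC)ccc1OC | intermediate
4 | (R)-1-(2,5-dimethoxyphenyl)-4-methylpent-3-en-1-ol | CC(C)=CC[C@@H](O)c1cc(OC)ccc1OC | intermediate
5 | 3-hydroxy-3-methylbutanoic acid | CC(C)(O)CC(=O)O | starting material
6 | triethylsilyl 3-methyl-3-(triethylsilyloxy)butanoate | CC[Si](CC)(CC)OC(=O)CC(C)(C)O[Si](CC)(CC)CC | intermediate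
7 | 3-methyl-3-(triethylsilyloxy)butanoic acid | CC[Si](CC)(CC)OC(C)(C)CC(=O)O | intermediate
8 | (R)-1-(2,5-dimethoxyphenyl)-4-methylpent-3-en-1-yl 3-methyl-3-(triethylsilyloxy)butanoate | CC(C)=CC[C@@H](OC(=O)CC(C)(C)O[Si](CC)(CC)CC)c1cc(OC)ccc1OC | intermediate
9 | (R)-1-(3,6-dioxocyclohexa-1,4-dien-1-yl)-4-methylpent-3-en-1-yl 3-methyl-3-(triethylsilyloxy)butanoate | CC(C)=CC[C@@H](OC(=O)CC(C)(C)O[Si](CC)(CC)CC)C1=CC(=O)C=CC1=O | intermediate
10 | succinic anhydride | O=C1CCC(=O)O1 | starting material
11 | 2,5-bis(trimethylsilyloxy)furan | C[Si](C)(C)Oc1ccc(O[Si](C)(C)C)o1 | intermediate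
12 | 2-substituted 5,8-epoxy-5,8-bis(trimethylsilyloxy)-4a,5,8,8a-tetrahydronaphthalene-1,4-dione (ring-fusion and bridgehead centres formed as a mixture and erased later; C1' is R) | CC(C)=CC[C@@H](OC(=O)CC(C)(C)O[Si](CC)(CC)CC)C1=CC(=O)C2C(C1=O)C1(O[Si](C)(C)C)C=CC2(O[Si](C)(C)C)O1 | intermediate
13 | 2-substituted 4a,8a-dihydronaphthalene-1,4,5,8-tetraone (C4a and C8a unassigned and erased later; C1' is R) | CC(C)=CC[C@@H](OC(=O)CC(C)(C)O[Si](CC)(CC)CC)C1=CC(=O)C2C(C1=O)C(=O)C=CC2=O | intermediate
14 | O-triethylsilyl-β-HIVS, (R)-1-(5,8-dihydroxy-1,4-dioxo-1,4-dihydronaphthalen-2-yl)-4-methylpent-3-en-1-yl 3-methyl-3-(triethylsilyloxy)butanoate | CC(C)=CC[C@@H](OC(=O)CC(C)(C)O[Si](CC)(CC)CC)C1=CC(=O)c2c(O)ccc(O)c2C1=O | intermediate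
15 | β-HIVS | CC(C)=CC[C@@H](OC(=O)CC(C)(C)O)C1=CC(=O)c2c(O)ccc(O)c2C1=O | target

Total step count: 8. Longest linear sequence: 6 (steps 1, 2, 4, 5, 7, 8).

Steps most likely to fail

Step 7. Electron transfer or conjugate addition from the very electron-rich diene may outrun cycloaddition, and a reduced quinone would then expel the C1' carboxylate through a quinone methide. The fallback sets out from acid 7 and rejoins at 14. It takes the naphthazarin nucleus ready-made and masked instead of building it last.
- Commercial naphthazarin is reduced with sodium dithionite to naphthalene-1,4,5,8-tetrol F1.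
- Bromochloromethane/Cs2CO3 in DMF bridges both peri pairs to give the bis(methylene acetal) naphtho[1,8-de:4,5-d'e']bis([1,3]dioxine) F2.
- NBS gives the single possible monobromide F3.
- Bromine–lithium exchange (t-BuLi, THF, −78 °C) and acylation with N-methoxy-N,4-dimethylpent-3-enamide give the aryl ketone F4.
- Reduction with (+)-DIP-Cl sets (R) in the carbinol F5.
- Anodic oxidation in aqueous acetonitrile releases both acetals to give shikonin F6.
- Steglich acylation of the side-chain hydroxyl of F6 with 7 gives 14, since the chelated phenols stay inert.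

Step 5. The tertiary silyl ether may be partly lost in the strongly acidic Ce(IV) medium, which would leave a mixture and a protic group that destroys the diene. The fallback sets out from 4 and 5 and rejoins at 9. It changes the order of events so that no silyl ether ever meets cerium.
- Alcohol 4 is esterified with unprotected 5 (DCC, DMAP; the tertiary hydroxyl is too hindered to compete) to give the hydroxy ester F7.
- CAN converts F7 into the hydroxy quinone F8, which has nothing acid-labile left.
- TESOTf/2,6-lutidine in CH2Cl2 at −78 °C, a base that does not add to quinones, silylates F8 to 9.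

Step 1. Facial selectivity may be insufficient, for example if the ortho-methoxy group perturbs the chair transition state, and no later step upgrades the enantiomeric purity. The fallback sets out from 4 and comes back at 4. It erases the stereocentre and resets it by reagent-controlled ketone reduction instead of allyl transfer.
- Dess–Martin periodinane/NaHCO3 oxidises 4 to 1-(2,5-dimethoxyphenyl)-4-methylpent-3-en-1-one F9.
- (+)-DIP-Cl (THF, −25 °C, diethanolamine work-up) should return (R)-4, because it distinguishes aryl from CH2R and does not hydroborate the trisubstituted alkene.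

Further compounds
F1 | step 7 | naphthalene-1,4,5,8-tetrol | Oc1ccc(O)c2c(O)ccc(O)c12
F2 | step 7 | naphtho[1,8-de:4,5-d'e']bis([1,3]dioxine) | c1cc2OCOc3ccc4OCOc1c4c23
F3 | step 7 | monobromide of F2 (Br ortho to an acetal oxygen) | Brc1cc2OCOc3ccc4OCOc1c4c23
F4 | step 7 | 4-methyl-1-(naphtho[1,8-de:4,5-d'e']bis([1,3]dioxin)-4-yl)pent-3-en-1-one | CC(C)=CCC(=O)c1cc2OCOc3ccc4OCOc1c4c23
F5 | step 7 | (R)-4-methyl-1-(naphtho[1,8-de:4,5-d'e']bis([1,3]dioxin)-4-yl)pent-3-en-1-ol | CC(C)=CC[C@@H](O)c1cc2OCOc3ccc4OCOc1c4c23
F6 | step 7 | shikonin | CC(C)=CC[C@@H](O)C1=CC(=O)c2c(O)ccc(O)c2C1=O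
F7 | step 5 | (R)-1-(2,5-dimethoxyphenyl)-4-methylpent-3-en-1-yl 3-hydroxy-3-methylbutanoate | CC(C)=CC[C@@H](OC(=O)CC(C)(C)O)c1cc(OC)ccc1OC
F8 | step 5 | (R)-1-(3,6-dioxocyclohexa-1,4-dien-1-yl)-4-methylpent-3-en-1-yl 3-hydroxy-3-methylbutanoate | CC(C)=CC[C@@H](OC(=O)CC(C)(C)O)C1=CC(=O)C=CC1=O
F9 | step 1 | 1-(2,5-dimethoxyphenyl)-4-methylpent-3-en-1-one | CC(C)=CCC(=O)c1cc(OC)ccc1OC
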